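All constants come from no measurement; the rest is arithmetic.

**Partner's claimants.** Follow partner through these flasks: the catalysed step and partner's own decay both draw on it.

all flasks: protic impurity 0.0300 M; catalyst 3.0 mM; time 30 s
- green: starting material 0.10 M (fed, over 25 s); partner 0.100 M; the addition at 30 °C, then warmed to 50 °C; the feed brings no volume worth counting
- teal: starting material 0.10 M; partner 0.100 M (in portions, 2, over 25 s); first portion at the start, last at 25 s; temperature 50 °C
- violet: starting material 0.10 M; partner 0.100 M (fed, over 25 s); all else is in the flask from the start; the feed brings no volume worth counting; temperature 50 °C
- ochre: starting material 0.10 M (fed, over 6.0 s); partner 0.100 M; all else is in the flask from the start; the feed brings no volume worth counting; temperature 50 °C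
- red: starting material 0.10 M; partner 0.100 M; everything together at the start; temperature 50 °C

    starting material + partner + catalyst → target + catalyst, rate k1*[starting material]*[partner]*[catalyst]/(1 + ([starting material]/sat1)) (sat1 = 0.103 M, k1 = 1540 /M²/s, Ea1 = 36.0 kJ/mol)
    starting material + protic impurity → quenched substrate (k2 = 1.80 /M/s, Ea2 = 60.0 kJ/mol)
    starting material + partner → uncatalysed product (k3 = 0.332 /M/s, Ea3 = 62.0 kJ/mol)
    partner → decomposed reagent (k4 = 0.162 /s, Ea4 = 80.0 kJ/mol)
    (constants at 50 °C)

- all constants are for 50 °C and move with temperature by the activation energies

- the best flask by amount of target, in percent of the starting material charged; "all alike" if 1.5 percentage points covers them all (green / teal / violet / ochre / red / all alike)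
- amount of target at the end, in percent of the starting material charged, green
- amount of target at the end, in percent of the starting material charged, teal
- amount of target at the end, in percent of the starting material charged, violet
- amount of target at the end, in percent of the starting material charged, ochre
- amount of target at the end, in percent of the starting material charged, red

**Starting rate.** Write A for [starting material]. In red the catalysed rate starts at 0.0234 M/s, and the denominator of the rate law has already cut it to 0.507 of its unsaturated value.

**What slows it.** With A held at its charge in red, partner falls in a pseudo-first-order way. In red the catalysed step takes it at 0.234 /s, decay at 0.162 /s and the uncatalysed step at 0.0332 /s. Together that is 0.430 /s, so the rate shrinks by a factor e every 2.33 s. With A held at its charge, the rate summed over that course gives 54.5 % of target, which is a catalysed share of partner of 0.546.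

But A falls as well. I assume it reaches half of its charge while partner dies away. The catalysed constant is then 0.156 /s, a further factor of 0.667, and the share is 0.465. The mean of the two shares gives my figure for red, 50.6 %.

**The crossing.** Setting the catalysed constant equal to decay gives 0.0532 M. This is the crossing concentration A×, the [starting material] at which the catalysed step and decay take partner equally fast. Partner's charge does not enter it.

Red begins above it. Ochre begins at zero, and its feed, even unconsumed, needs 3.19 s to reach A×. Decay by itself leaves 59.6 % of partner by then, so I place ochre below red.

Cooling lowers decay faster than the catalysed step, as 80.0 kJ/mol stands above 36.0 kJ/mol, so green's A× lies lower during its addition, and I put green first. For teal and violet I commit to no figure.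

**The outcome.** The forecast names green, with 51 % for green, 41 % for teal, 45 % for violet, 36 % for ochre and 48 % for red against my 50.6 %, and says of cold green: “Partner decay nearly stops”. The simulation gives 51.1 % for green, 41.3 % for teal, 43.6 % for violet, 36.0 % for ochre and 48.6 % for red, so green leads and ochre is lowest.

**Crossing reused.** Red, which starts above A×, ends with 0.0486 M of target beside 0.0457 M of decomposed reagent. Ochre, which starts below it, ends with 0.0360 M of target beside 0.0604 M of decomposed reagent. The neighbour of ochre charged with 0.0018 M of catalyst has A× at 0.135 M, above the whole charge of 0.10 M. That neighbour ends with 0.0677 M of decomposed reagent and 0.0276 M of target, which is 27.6 % of the starting material charged.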